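**Retrosynthetic overview**
1. 33 ⇐ 32 ⇐ 30 ⇐ 29 by late carbamoylation and deprotection. Both arenes come intact from resorcinol, so the only ring formed is the 22-membered [7.7]paracyclophane ring.
2. 29 ⇐ seco bromide 28: ring closure at C6′–C7′ by nickel-hydride radical hydroalkylation of the terminal olefin with the racemic benzylic bromide (sets C7′).
3. 26 ⇐ 23 ⇐ 19: C7–butyl bond by stereoconvergent nickel radical Negishi coupling (sets C7). Tether and side chain exchange roles between the two couplings, so one ligand antipode can give the two benzylic centers their opposite spatial sense.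
4. 19 ⇐ aryllithium of olefin 15 + aldehyde 17 (hydroformylated 15): one building block serves both halves.
5. 15 ⇐ resorcinol by C–H borylation, one-carbon homologation to the aldehyde, (Z)-crotylboration (C1/C2) and B-alkyl Suzuki coupling with vinyl bromide.

Assumption: the SMILES is read literally (C1/C1′ R, C2/C2′ S, C7 and C7′ both S; because Cl raises the side-chain priority, the two benzylic centers have opposite spatial sense relative to ring, tether and side chain, so they are set separately), and 5-chloropentanal and butylzinc bromide (0.5 M in THF) are bought.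

Locants: ring X carries C1 and the chlorobutyl carbon C7′; ring Y carries C1′ and the butyl carbon C7. C1–C6 run from ring X to C7; C1′–C6′ run from ring Y to C7′. MOM = CH2OCH3, TBS = Si(CH3)2C(CH3)3.

**Route**

Step 1
Reactants: 1 resorcinol
Product: 2 1,3-bis(methoxymethoxy)benzene
Conditions: NaH (2.2 equiv), MOMCl (2.2 equiv), DMF, 0 °C to rt
Reagents that add atoms: chloromethyl methyl ether, COCCl
Why: Williamson etherification of both phenoxides; the MOM acetals later direct lithiation to the carbon between them and are removed by mild acid.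

Step 2
Reactants: 2 1,3-bis(methoxymethoxy)benzene
Product: 3 2-[3,5-bis(methoxymethoxy)phenyl]-4,4,5,5-tetramethyl-1,3,2-dioxaborolane
Conditions: [Ir(OMe)(cod)]2 (1.5 mol%), 4,4′-di-tert-butyl-2,2′-bipyridine (3 mol%), B2pin2 (1.0 equiv), THF, 80 °C
Reagents that add atoms: bis(pinacolato)diboron, CC1(C)OB(OC1(C)C)B1OC(C)(C)C(C)(C)O1
Why: sterically controlled iridium-catalysed C–H borylation (Hartwig–Miyaura) goes to C5, the only C–H without an ortho substituent.

Step 3
Reactants: 3 aryl pinacol boronate; 4 dichloromethane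
Product: 7 3,5-bis(methoxymethoxy)benzaldehyde, via dichloromethyllithium 5 (not isolated), via alpha-chloro boronate 6 (not isolated)
Conditions: CH2Cl2, n-BuLi, THF, −100 °C; add 3, warm to rt; then NaBO3·4H2O, THF/H2O, rt
Reagents that add atoms: sodium perborate, [Na+].[O-]OB=O
Why: Matteson homologation (1,2-aryl shift in the boronate complex of LiCHCl2) followed by C–B oxidation gives a chlorohydrin that collapses to the aldehyde.

Step 4
Reactants: 7 3,5-bis(methoxymethoxy)benzaldehyde; 8 cis-2-butene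
Product: 11 (1R,2S)-1-[3,5-bis(methoxymethoxy)phenyl]-2-methylbut-3-en-1-ol, via (Z)-crotylpotassium 9 (not isolated), via (Z)-crotylbis(isopinocampheyl)borane 10 (not isolated)
Conditions: cis-2-butene, KOtBu, n-BuLi, THF, −78 to −45 °C; (+)-Ipc2BOMe, −78 °C; BF3·OEt2; 7, −78 °C; then NaOH, H2O2
Reagents that add atoms: none
Why: Brown (Z)-crotylboration through a closed chair transition state gives the syn adduct, and the isopinocampheyl groups derived from (−)-α-pinene direct attack to the Re face of the aldehyde, setting (1R,2S); residual minor enantiomer is removed later as separable diastereomers.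

Step 5
Reactants: 11 syn homoallylic alcohol
Product: 12 tert-butyl{[(1R,2S)-1-[3,5-bis(methoxymethoxy)phenyl]-2-methylbut-3-en-1-yl]oxy}dimethylsilane
Conditions: TBSCl, imidazole, DMF, 40 °C
Reagents that add atoms: tert-butyldimethylsilyl chloride, CC(C)(C)[Si](C)(C)Cl
Why: silylation masks the carbinol against the organolithium, zinc and silane reagents that follow and is orthogonal to the MOM ethers.

Step 6
Reactants: 12 TBS ether; 13 vinyl bromide
Product: 15 tert-butyl{[(1R,2S)-1-[3,5-bis(methoxymethoxy)phenyl]-2-methylhex-5-en-1-yl]oxy}dimethylsilane, via B-alkyl-9-BBN 14 (not isolated)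
Conditions: 9-BBN, THF, rt; then vinyl bromide, Pd(dppf)Cl2 (5 mol%), 3 M NaOH, THF, 60 °C
Reagents that add atoms: none
Why: anti-Markovnikov hydroboration followed by B-alkyl Suzuki–Miyaura coupling extends the chain by two carbons to a terminal olefin without touching C1/C2.

Step 7
Reactants: 15 terminal olefin; 16 carbon monoxide
Product: 17 (6S,7R)-7-[3,5-bis(methoxymethoxy)phenyl]-7-[(tert-butyldimethylsilyl)oxy]-6-methylheptanal
Conditions: Rh(acac)(CO)2 (1 mol%), BiPhePhos (2 mol%), CO/H2 (1:1, 10 bar), toluene, 70 °C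
Reagents that add atoms: none
Why: linear-selective rhodium/bisphosphite hydroformylation turns the terminal olefin into the aldehyde whose carbonyl carbon becomes C7.

Step 8
Reactants: 15 terminal olefin (becomes ring Y); 17 aldehyde (becomes ring X)
Product: 19 seco alcohol ArY–CH(OH)–(CH2)4–CH(CH3)–CH(OTBS)–ArX (both C7 epimers), via aryllithium 18 (not isolated)
Conditions: 15 (1.1 equiv), n-BuLi (1.05 equiv), THF, 0 °C; then 17, −78 °C; H2O quench
Reagents that add atoms: none
Why: directed ortho-metalation between the two MOM ethers followed by 1,2-addition of the aryllithium to the aldehyde joins the halves; the C7 carbinol configuration is irrelevant because it is erased in step 9.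

Step 9
Reactants: 19 seco alcohol; 20 butylzinc bromide
Product: 23 (7S)-butyl seco compound, via mesylate 21 (not isolated), via benzylic bromide 22 (not isolated)
Conditions: MsCl, Et3N, THF, −30 °C; LiBr, to 0 °C; then NiBr2·diglyme (10 mol%), (S)-iPr-Pybox (13 mol%), n-BuZnBr (1.6 equiv), DMA/THF, 0 °C
Reagents that add atoms: none
Why: nickel/Pybox stereoconvergent Negishi coupling of a racemic secondary benzylic bromide, in which bromine abstraction gives a planar benzylic radical from either epimer and the chiral nickel–butyl complex captures it to set (S)-C7 under catalyst control (ligand antipode assigned by analogy, to be confirmed on a model; its mirror image is equally available).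

Step 10
Reactants: 23 (7S)-butyl seco compound; 24 5-chloropentanal
Product: 26 ring X benzylic alcohol ArX–CH(OH)–(CH2)4Cl (both C7′ epimers), via aryllithium 25 (not isolated)
Conditions: n-BuLi (1.2 equiv), THF, 0 °C; then 5-chloropentanal (1.5 equiv), −78 °C; H2O quench
Reagents that add atoms: none
Why: directed ortho-metalation of the only remaining C–H flanked by two MOM ethers (ring X), then 1,2-addition to the aldehyde, installs C7′ with its chlorobutyl chain; the alkyl chloride is only introduced after the lithiation.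

Step 11
Reactants: 26 ring X benzylic alcohol
Product: 29 bis-TBS tetra-MOM macrocycle (1R,2S,7S,1′R,2′S,7′S), via mesylate 27 (not isolated), via benzylic bromide 28 (not isolated)
Conditions: MsCl, Et3N, THF, −30 °C; LiBr; then syringe-pump addition (12 h) to NiBr2·diglyme (20 mol%), (S)-iPr-Pybox (26 mol%), (EtO)2MeSiH (3 equiv), KF (3 equiv), DMA/THF, 10 °C, 2 mM final
Reagents that add atoms: none
Why: Proposed new method: the benzylic radical formed from 28 by nickel is captured by the chiral Pybox–nickel primary alkyl generated by anti-Markovnikov nickel-hydride insertion into the tethered terminal olefin, and C–C reductive elimination closes the 22-membered ring and sets (S)-C7′ with the same ligand antipode as step 9 because side chain and tether have exchanged roles; the closest known reactions are the nickel/Pybox stereoconvergent Negishi coupling of racemic benzylic bromides with alkylzincs and nickel-hydride hydroalkylation of unactivated terminal olefins with alkyl halides (silane plus fluoride or carbonate base), including enantioconvergent versions with activated secondary electrophiles.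

Step 12
Reactants: 29 bis-TBS tetra-MOM macrocycle
Product: 30 macrocyclic diol (tetra-MOM)
Conditions: TBAF (4 equiv), THF, rt to 40 °C
Reagents that add atoms: none
Why: fluoride desilylation frees only the two benzylic carbinols, while the MOM ethers and the primary chloride are untouched.

Step 13
Reactants: 30 macrocyclic diol
Product: 32 bis-carbamate (tetra-MOM), via bis(trichloroacetylcarbamate) 31 (not isolated)
Conditions: Cl3CC(O)NCO (3 equiv), CH2Cl2, 0 °C; then K2CO3, MeOH, rt
Reagents that add atoms: trichloroacetyl isocyanate, O=C=NC(=O)C(Cl)(Cl)Cl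
Why: acyl isocyanate addition to the hindered secondary alcohols followed by mild methanolysis of the trichloroacetyl group gives the primary carbamates with retention at C1 and C1′.

Step 14
Reactants: 32 bis-carbamate (tetra-MOM)
Product: 33 target CNP0117394.1
Conditions: HCl (2 M), MeOH, 40 °C
Reagents that add atoms: none
Why: acid-catalysed acetal exchange removes the four aryl MOM ethers; the carbamates sit on benzylic carbons meta to the ring oxygens, so they are not activated toward solvolysis.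

**Compound list**
1 | resorcinol | Oc1cccc(O)c1 | starting material
2 | 1,3-bis(methoxymethoxy)benzene | COCOc1cccc(OCOC)c1 | intermediate
3 | 2-[3,5-bis(methoxymethoxy)phenyl]-4,4,5,5-tetramethyl-1,3,2-dioxaborolane | COCOc1cc(OCOC)cc(c1)B1OC(C)(C)C(C)(C)O1 | intermediate
4 | dichloromethane | ClCCl | starting material
5 | (dichloromethyl)lithium | [Li]C(Cl)Cl | intermediate
6 | 2-{chloro[3,5-bis(methoxymethoxy)phenyl]methyl}-4,4,5,5-tetramethyl-1,3,2-dioxaborolane (racemic) | COCOc1cc(OCOC)cc(c1)C(Cl)B1OC(C)(C)C(C)(C)O1 | intermediate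
7 | 3,5-bis(methoxymethoxy)benzaldehyde | COCOc1cc(OCOC)cc(C=O)c1 | intermediate
8 | cis-2-butene | C/C=C\C | starting material
9 | (Z)-but-2-enylpotassium | C/C=C\C[K] | intermediate
10 | (Z)-crotylbis(isopinocampheyl)borane, Ipc groups from (−)-α-pinene | C/C=C\CB([C@H]1C[C@H]2C[C@@H]([C@@H]1C)C2(C)C)[C@H]1C[C@H]2C[C@@H]([C@@H]1C)C2(C)C | intermediate
11 | (1R,2S)-1-[3,5-bis(methoxymethoxy)phenyl]-2-methylbut-3-en-1-ol | C=C[C@H](C)[C@@H](O)c1cc(OCOC)cc(OCOC)c1 | intermediate
12 | tert-butyl{[(1R,2S)-1-[3,5-bis(methoxymethoxy)phenyl]-2-methylbut-3-en-1-yl]oxy}dimethylsilane | C=C[C@H](C)[C@@H](O[Si](C)(C)C(C)(C)C)c1cc(OCOC)cc(OCOC)c1 | intermediate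
13 | vinyl bromide | C=CBr | starting material
14 | 9-[(3S,4R)-4-[3,5-bis(methoxymethoxy)phenyl]-4-(TBS-oxy)-3-methylbutyl]-9-borabicyclo[3.3.1]nonane | C1CC2CCCC(C1)B2CC[C@H](C)[C@@H](O[Si](C)(C)C(C)(C)C)c1cc(OCOC)cc(OCOC)c1 | intermediate
15 | tert-butyl{[(1R,2S)-1-[3,5-bis(methoxymethoxy)phenyl]-2-methylhex-5-en-1-yl]oxy}dimethylsilane | C=CCC[C@H](C)[C@@H](O[Si](C)(C)C(C)(C)C)c1cc(OCOC)cc(OCOC)c1 | intermediate
16 | carbon monoxide | [C-]#[O+] | starting material
17 | (6S,7R)-7-[3,5-bis(methoxymethoxy)phenyl]-7-[(tert-butyldimethylsilyl)oxy]-6-methylheptanal | O=CCCCC[C@H](C)[C@@H](O[Si](C)(C)C(C)(C)C)c1cc(OCOC)cc(OCOC)c1 | intermediate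
18 | {4-[(1R,2S)-1-(TBS-oxy)-2-methylhex-5-en-1-yl]-2,6-bis(methoxymethoxy)phenyl}lithium | [Li]c1c(OCOC)cc(cc1OCOC)[C@H](O[Si](C)(C)C(C)(C)C)[C@@H](C)CCC=C | intermediate
19 | seco alcohol: ring Y [2,6-bis(MOM-oxy)-4-((1′R,2′S)-1′-TBS-oxy-2′-methylhex-5′-enyl)phenyl] bears CH(OH) (C7, both epimers) linked by (CH2)4 to (2S)-CH(CH3)–(1R)-CH(OTBS)–[3,5-bis(MOM-oxy)phenyl] (ring X) | OC(CCCC[C@H](C)[C@@H](O[Si](C)(C)C(C)(C)C)c1cc(OCOC)cc(OCOC)c1)c1c(OCOC)cc(cc1OCOC)[C@H](O[Si](C)(C)C(C)(C)C)[C@@H](C)CCC=C | intermediate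
20 | butylzinc bromide | CCCC[Zn]Br | starting material
21 | C7 methanesulfonate of 19 (both epimers) | CS(=O)(=O)OC(CCCC[C@H](C)[C@@H](O[Si](C)(C)C(C)(C)C)c1cc(OCOC)cc(OCOC)c1)c1c(OCOC)cc(cc1OCOC)[C@H](O[Si](C)(C)C(C)(C)C)[C@@H](C)CCC=C | intermediate
22 | C7 bromide corresponding to 19 (both epimers) | BrC(CCCC[C@H](C)[C@@H](O[Si](C)(C)C(C)(C)C)c1cc(OCOC)cc(OCOC)c1)c1c(OCOC)cc(cc1OCOC)[C@H](O[Si](C)(C)C(C)(C)C)[C@@H](C)CCC=C | intermediate
23 | (7S)-butyl seco compound: as 19 with C7 = (S)-CH(n-Bu); ring X position between the MOM ethers still C–H; ring Y chain ends in the C5′=C6′ olefin | CCCC[C@@H](CCCC[C@H](C)[C@@H](O[Si](C)(C)C(C)(C)C)c1cc(OCOC)cc(OCOC)c1)c1c(OCOC)cc(cc1OCOC)[C@H](O[Si](C)(C)C(C)(C)C)[C@@H](C)CCC=C | intermediate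
24 | 5-chloropentanal | O=CCCCCCl | starting material
25 | ring X aryllithium of 23 (Li between the two MOM ethers) | CCCC[C@@H](CCCC[C@H](C)[C@@H](O[Si](C)(C)C(C)(C)C)c1cc(OCOC)c([Li])c(OCOC)c1)c1c(OCOC)cc(cc1OCOC)[C@H](O[Si](C)(C)C(C)(C)C)[C@@H](C)CCC=C | intermediate
26 | 23 carrying CH(OH)(CH2)4Cl (C7′, both epimers) on ring X between the MOM ethers | CCCC[C@@H](CCCC[C@H](C)[C@@H](O[Si](C)(C)C(C)(C)C)c1cc(OCOC)c(C(O)CCCCCl)c(OCOC)c1)c1c(OCOC)cc(cc1OCOC)[C@H](O[Si](C)(C)C(C)(C)C)[C@@H](C)CCC=C | intermediate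
27 | C7′ methanesulfonate of 26 (both epimers) | CCCC[C@@H](CCCC[C@H](C)[C@@H](O[Si](C)(C)C(C)(C)C)c1cc(OCOC)c(C(OS(C)(=O)=O)CCCCCl)c(OCOC)c1)c1c(OCOC)cc(cc1OCOC)[C@H](O[Si](C)(C)C(C)(C)C)[C@@H](C)CCC=C | intermediate
28 | C7′ bromide corresponding to 26 (both epimers) | CCCC[C@@H](CCCC[C@H](C)[C@@H](O[Si](C)(C)C(C)(C)C)c1cc(OCOC)c(C(Br)CCCCCl)c(OCOC)c1)c1c(OCOC)cc(cc1OCOC)[C@H](O[Si](C)(C)C(C)(C)C)[C@@H](C)CCC=C | intermediate
29 | bis-TBS tetra-MOM [7.7]paracyclophane, (1R,2S,7S,1′R,2′S,7′S) | CCCC[C@H]1CCCC[C@H](C)[C@@H](O[Si](C)(C)C(C)(C)C)c2cc(OCOC)c(c(OCOC)c2)[C@H](CCCCCl)CCCC[C@H](C)[C@@H](O[Si](C)(C)C(C)(C)C)c2cc(OCOC)c1c(OCOC)c2 | intermediate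
30 | tetra-MOM macrocyclic 1,1′-diol, same configuration | CCCC[C@H]1CCCC[C@H](C)[C@@H](O)c2cc(OCOC)c(c(OCOC)c2)[C@H](CCCCCl)CCCC[C@H](C)[C@@H](O)c2cc(OCOC)c1c(OCOC)c2 | intermediate
31 | tetra-MOM macrocyclic bis(N-trichloroacetylcarbamate) | CCCC[C@H]1CCCC[C@H](C)[C@@H](OC(=O)NC(=O)C(Cl)(Cl)Cl)c2cc(OCOC)c(c(OCOC)c2)[C@H](CCCCCl)CCCC[C@H](C)[C@@H](OC(=O)NC(=O)C(Cl)(Cl)Cl)c2cc(OCOC)c1c(OCOC)c2 | intermediate
32 | tetra-MOM macrocyclic bis-carbamate | CCCC[C@H]1CCCC[C@H](C)[C@@H](OC(N)=O)c2cc(OCOC)c(c(OCOC)c2)[C@H](CCCCCl)CCCC[C@H](C)[C@@H](OC(N)=O)c2cc(OCOC)c1c(OCOC)c2 | intermediate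
33 | CNP0117394.1 | CCCC[C@H]1CCCC[C@H](C)[C@@H](OC(N)=O)c2cc(O)c(c(O)c2)[C@H](CCCCCl)CCCC[C@H](C)[C@@H](OC(N)=O)c2cc(O)c1c(O)c2 | target

**Totals**
Total step count: 14. Longest linear sequence: 14 steps (resorcinol to 33; olefin 15 is used twice, as the aryllithium and as the source of aldehyde 17).

**Three steps most likely to fail**

Step 11 (macrocyclisation). The reaction is new, and hydrodebromination, oligomerisation and poor control at C7′ are all possible. Fallback, from 23 back to 29: lithiate 23 to aryllithium 25 and add acrolein (THF, −78 °C) to give allylic alcohol F1. Ring-closing metathesis with second-generation Grubbs catalyst (CH2Cl2, 1 mM, 40 °C) gives macrocyclic allylic alcohol F2. Diimide (TsNHNH2, NaOAc, THF/H2O, 65 °C) gives saturated macrocyclic alcohol F3, and CBr4/PPh3 gives macrocyclic bromide F4. An intermolecular stereoconvergent Negishi coupling with 4-chlorobutylzinc bromide F5 (from 1-bromo-4-chlorobutane and Zn dust in DMA), NiBr2·diglyme and (R)-iPr-Pybox then delivers 29. The mirror-image ligand is used because here the tether sits on the electrophile and the side chain arrives from zinc.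

Step 9 (Negishi coupling on a benzylic bromide flanked by two MOM ethers). The bromide may ionise, eliminate or be attacked by a neighbouring MOM oxygen, and catalyst control on so hindered a radical is untested. Fallback, from 15 back to 23, sets C7 by a two-electron conjugate addition instead. Lithiate 15 to aryllithium 18 and quench with DMF to give aryl aldehyde F6. Wittig reaction with Ph3P=CHC(O)SEt (toluene, 80 °C) gives (E)-thioenoate F7. Conjugate addition of BuMgBr with CuBr·SMe2 and the Josiphos antipode that gives (S) (t-BuOMe, −75 °C) gives beta-butyl thioester F8. LiAlH4 gives primary alcohol F9 and CBr4/PPh3 gives primary bromide F10. An alkyl–alkyl Suzuki coupling of F10 with borane 14 (made from 12 and 9-BBN; Pd(OAc)2, PCy3, K3PO4·H2O, THF, rt) rejoins the route at 23.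

Step 10 (late aryllithium addition to an enolisable, sensitive chloro aldehyde). Enolisation of 24 by the hindered aryllithium would return 23. Fallback, from 23 back to 26, reverses the polarity of the C–C bond formation. Aryllithium 25 is quenched with DMF to give ring X aryl aldehyde F11, and 4-chlorobutylmagnesium bromide F12 (from 1-bromo-4-chlorobutane and Mg, THF, −78 °C) adds to it to give 26.

**Further compounds**
F1 | step 11 | 23 carrying CH(OH)CH=CH2 on ring X between the MOM ethers (both epimers) | CCCC[C@@H](CCCC[C@H](C)[C@@H](O[Si](C)(C)C(C)(C)C)c1cc(OCOC)c(C(O)C=C)c(OCOC)c1)c1c(OCOC)cc(cc1OCOC)[C@H](O[Si](C)(C)C(C)(C)C)[C@@H](C)CCC=C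
F2 | step 11 | macrocyclic allylic alcohol, C7′–OH with C5′=C6′ olefin (E/Z and C7′ epimers) | CCCC[C@H]1CCCC[C@H](C)[C@@H](O[Si](C)(C)C(C)(C)C)c2cc(OCOC)c(c(OCOC)c2)C(O)C=CCC[C@H](C)[C@@H](O[Si](C)(C)C(C)(C)C)c2cc(OCOC)c1c(OCOC)c2
F3 | step 11 | saturated macrocyclic C7′ alcohol (both epimers) | CCCC[C@H]1CCCC[C@H](C)[C@@H](O[Si](C)(C)C(C)(C)C)c2cc(OCOC)c(c(OCOC)c2)C(O)CCCC[C@H](C)[C@@H](O[Si](C)(C)C(C)(C)C)c2cc(OCOC)c1c(OCOC)c2
F4 | step 11 | macrocyclic C7′ bromide (both epimers) | CCCC[C@H]1CCCC[C@H](C)[C@@H](O[Si](C)(C)C(C)(C)C)c2cc(OCOC)c(c(OCOC)c2)C(Br)CCCC[C@H](C)[C@@H](O[Si](C)(C)C(C)(C)C)c2cc(OCOC)c1c(OCOC)c2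
F5 | step 11 | 4-chlorobutylzinc bromide | ClCCCC[Zn]Br
F6 | step 9 | 4-[(1R,2S)-1-(TBS-oxy)-2-methylhex-5-en-1-yl]-2,6-bis(methoxymethoxy)benzaldehyde | O=Cc1c(OCOC)cc(cc1OCOC)[C@H](O[Si](C)(C)C(C)(C)C)[C@@H](C)CCC=C
F7 | step 9 | S-ethyl (E)-3-aryl-prop-2-enethioate of F6 | CCSC(=O)/C=C/c1c(OCOC)cc(cc1OCOC)[C@H](O[Si](C)(C)C(C)(C)C)[C@@H](C)CCC=C
F8 | step 9 | S-ethyl (3S)-3-arylheptanethioate | CCCC[C@@H](CC(=O)SCC)c1c(OCOC)cc(cc1OCOC)[C@H](O[Si](C)(C)C(C)(C)C)[C@@H](C)CCC=C
F9 | step 9 | (3S)-3-arylheptan-1-ol | CCCC[C@@H](CCO)c1c(OCOC)cc(cc1OCOC)[C@H](O[Si](C)(C)C(C)(C)C)[C@@H](C)CCC=C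
F10 | step 9 | (3S)-3-aryl-1-bromoheptane | CCCC[C@@H](CCBr)c1c(OCOC)cc(cc1OCOC)[C@H](O[Si](C)(C)C(C)(C)C)[C@@H](C)CCC=C
F11 | step 10 | 23 carrying CHO on ring X between the MOM ethers | CCCC[C@@H](CCCC[C@H](C)[C@@H](O[Si](C)(C)C(C)(C)C)c1cc(OCOC)c(C=O)c(OCOC)c1)c1c(OCOC)cc(cc1OCOC)[C@H](O[Si](C)(C)C(C)(C)C)[C@@H](C)CCC=C
F12 | step 10 | 4-chlorobutylmagnesium bromide | ClCCCC[Mg]Br
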